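Ring A is numbered C1 (CO2H), C2 (OMe), C3 (prenyl), C4 (OH), C5 (prenyl), C6 (CH2CH2Ar). The retrosynthesis cuts C3–C4 and C5–C6.
Enabling feature: C6–C1–C2–C3, with the carboxyl on C1 and the methoxy on C2, is the diene C6–C5–C4–C3 of a 4-methoxy-2-pyrone-5-carboxylate. C4(O)–C5(prenyl) is a two-carbon ynol ether, and the C4 oxygen lies para to the C1 carboxyl, where polarity matching places it.
The pyrone is cut at O1–C2 and at C5–C6, giving a 2-prenyl-3-oxoglutarate and O-silylated phloretic acid chloride. The ynol ether goes back to a 4-methylpent-3-enoate plus one carbon from CH2Br2.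
Forward: the pyrone ring is built first (C-acylation, lactonisation, O-methylation), then ring A by [4+2] cycloaddition and loss of CO2. Ring B is bought as phloretic acid.
The carboxyl is carried as a 2-(trimethylsilyl)ethyl ester, so one fluoride treatment frees the acid and both phenols.
The target has no stereocentre and no E/Z alkene, so nothing stereochemical has to be set.

Key step: step 9

Assumption: pyrone atoms are numbered O1, C2 (lactone C=O), C3 to C6 in all names so that the mapping onto ring A stays visible. All un-numbered reagents are purchased.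

Step 1
Reactants: 1 dimethyl 3-oxopentanedioate (dimethyl acetonedicarboxylate)
Product: 2 bis[2-(trimethylsilyl)ethyl] 3-oxopentanedioate
Conditions: Me3SiCH2CH2OH (3 equiv), DMAP (cat.), toluene, reflux, 4 Å sieves in a Soxhlet head
Reagents that add atoms: 2-(trimethylsilyl)ethanol, C[Si](C)(C)CCO
Why: DMAP-catalysed transesterification of a β-keto ester, a class that exchanges its alkoxy groups readily, is driven to the diester by trapping methanol on the sieves.

Step 2
Reactants: 2 bis[2-(trimethylsilyl)ethyl] 3-oxopentanedioate; 3 prenyl bromide (1-bromo-3-methylbut-2-ene)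
Product: 4 bis[2-(trimethylsilyl)ethyl] 2-(3-methylbut-2-enyl)-3-oxopentanedioate (racemic)
Conditions: 2 (1.5 equiv), NaH (1 equiv), THF, 0 °C; then 3 (1 equiv), 0 °C to rt
Reagents that add atoms: none
Why: SN2 C-alkylation of a β-keto ester sodium enolate by a soft primary allylic bromide, with 2 in excess to hold back double alkylation; the new C2 stereocentre is racemic, labile and becomes sp2 in step 5.

Step 3
Reactants: 5 3-(4-hydroxyphenyl)propanoic acid (phloretic acid)
Product: 7 3-[4-(triisopropylsilyloxy)phenyl]propanoic acid, via bis-silylated phloretic acid 6 (not isolated)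
Conditions: i-Pr3SiCl (2.2 equiv), imidazole, DMF, rt; then K2CO3, MeOH/THF/H2O, rt; 1 M HCl to pH 3
Reagents that add atoms: chlorotriisopropylsilane, CC(C)[Si](Cl)(C(C)C)C(C)C
Why: Imidazole-promoted silylation caps both acidic oxygens, and mild carbonate hydrolysis then removes only the much more labile silyl ester while the aryl triisopropylsilyl ether stays.

Step 4
Reactants: 7 3-[4-(triisopropylsilyloxy)phenyl]propanoic acid
Product: 8 3-[4-(triisopropylsilyloxy)phenyl]propanoyl chloride
Conditions: (COCl)2, DMF (cat.), CH2Cl2, 0 °C to rt; concentrate, use crude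
Reagents that add atoms: oxalyl chloride, O=C(Cl)C(=O)Cl
Why: Acid chloride formation by Vilsmeier-type activation is tolerated by an aryl triisopropylsilyl ether and leaves only gases behind.

Step 5
Reactants: 4 bis[2-(trimethylsilyl)ethyl] 2-(3-methylbut-2-enyl)-3-oxopentanedioate; 8 3-[4-(triisopropylsilyloxy)phenyl]propanoyl chloride
Product: 10 2-(trimethylsilyl)ethyl 4-hydroxy-3-(3-methylbut-2-enyl)-2-oxo-6-{2-[4-(triisopropylsilyloxy)phenyl]ethyl}-2H-pyran-5-carboxylate, via acylated oxoglutarate 9 (not isolated)
Conditions: MgCl2, pyridine, CH2Cl2, 0 °C to rt; cold 1 M HCl wash; crude, DBU (1.2 equiv), toluene, 80 °C; cold 1 M HCl wash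
Reagents that add atoms: none
Why: Soft-enolisation C-acylation of the magnesium chelate occurs at the unsubstituted, more acidic C4 methylene because only that product can rest as a tricarbonyl chelate, and the enol oxygen of the new ketone then attacks the one ester it can reach through a six-membered transition state (6-exo-trig lactonisation), which erases both labile stereocentres of 9.

Step 6
Reactants: 10 2-(trimethylsilyl)ethyl 4-hydroxy-3-(3-methylbut-2-enyl)-2-oxo-6-{2-[4-(triisopropylsilyloxy)phenyl]ethyl}-2H-pyran-5-carboxylate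
Product: 11 2-(trimethylsilyl)ethyl 4-methoxy-3-(3-methylbut-2-enyl)-2-oxo-6-{2-[4-(triisopropylsilyloxy)phenyl]ethyl}-2H-pyran-5-carboxylate
Conditions: Me2SO4, K2CO3, acetone, reflux
Reagents that add atoms: dimethyl sulfate, COS(=O)(=O)OC
Why: O-alkylation of the pyronate anion with a hard methylating agent is the standard passage from 4-hydroxy-2-pyrones to 4-methoxy-2-pyrones, since the charge sits mainly on O4, and any 2-methoxy-4-pyrone isomer should be separable by chromatography.

Step 7
Reactants: 12 4-methylpent-3-enoic acid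
Product: 13 methyl 4-methylpent-3-enoate
Conditions: MeI, K2CO3, DMF, rt
Reagents that add atoms: iodomethane, CI
Why: Carboxylate SN2 alkylation esterifies without the acid that would close this β,γ-unsaturated acid to the γ,γ-dimethyl lactone and without a base strong enough to move the alkene into conjugation.

Step 8
Reactants: 13 methyl 4-methylpent-3-enoate
Product: 16 triisopropyl(5-methylhex-4-en-1-ynyloxy)silane, via lithium dibromoenolate 14 (not isolated), via lithium ynolate 15 (not isolated)
Conditions: CH2Br2, lithium 2,2,6,6-tetramethylpiperidide, THF, −78 °C; 13; LiN(SiMe3)2, −78 °C; n-BuLi, −78 °C to rt; i-Pr3SiCl, 0 °C to rt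
Reagents that add atoms: dibromomethane, BrCBr; chlorotriisopropylsilane, CC(C)[Si](Cl)(C(C)C)C(C)C
Why: Kowalski ester homologation, in which LiCHBr2 adds to the ester at −78 °C, dibromoenolate 14 undergoes Br/Li exchange and a 1,2-shift of the 3-methylbut-2-enyl group onto the carbenoid carbon to give ynolate 15, and the bulky silyl chloride traps 15 on oxygen.

Step 9
Reactants: 11 2-(trimethylsilyl)ethyl 4-methoxy-3-(3-methylbut-2-enyl)-2-oxo-6-{2-[4-(triisopropylsilyloxy)phenyl]ethyl}-2H-pyran-5-carboxylate; 16 triisopropyl(5-methylhex-4-en-1-ynyloxy)silane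
Product: 18 2-(trimethylsilyl)ethyl 2-methoxy-3,5-bis(3-methylbut-2-enyl)-4-(triisopropylsilyloxy)-6-{2-[4-(triisopropylsilyloxy)phenyl]ethyl}benzoate, via bridged lactone 17 (not isolated)
Conditions: 16 (3 equiv), BHT (cat.), toluene (1 M), 130 °C, base-washed sealed tube, Ar
Reagents that add atoms: none
Why: Pyrone 11 is the electron-poor 4π partner (lactone C=O and C5 ester make C6 its acceptor terminus, the 4-methoxy group makes C3 its donor terminus) and ynol ether 16 the electron-rich 2π partner, so an inverse-electron-demand [4+2] cycloaddition, concerted but strongly asynchronous or stepwise through a silylketenium/dienolate ion pair, joins the prenyl-bearing alkyne carbon to C6 first and the oxygen-bearing carbon to C3 second. This intermolecular [4+2] annulation closes the one new ring, the six-membered carbocycle that becomes ring A, by forming the target bonds C5–C6 and C3–C4. The 2-oxabicyclo[2.2.2]octadienone 17 then loses CO2 in an irreversible retro-[4+2] at the reaction temperature, leaving the benzene ring with its methoxy and silyloxy oxygens already differentiated. The closest known reaction type is the Diels–Alder/decarboxylation of 2-pyrone-5-carboxylates such as coumalates and isodehydroacetates with ynamines and ynol ethers. The two bridgehead stereocentres of 17 form as a racemate, with their relative configuration fixed by the bicycle, and vanish with CO2, so no stereocontrol is needed. The selectivity required is regiochemical and rests on this polarity match, both substituent effects in 11 pointing the same way, while the prenyl alkenes are far too weakly nucleophilic to compete and excess 16 at high concentration offsets the crowding of the fully substituted diene.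

Step 10
Reactants: 18 2-(trimethylsilyl)ethyl 2-methoxy-3,5-bis(3-methylbut-2-enyl)-4-(triisopropylsilyloxy)-6-{2-[4-(triisopropylsilyloxy)phenyl]ethyl}benzoate
Product: 19 4-hydroxy-6-[2-(4-hydroxyphenyl)ethyl]-2-methoxy-3,5-bis(3-methylbut-2-enyl)benzoic acid (CNP0254933.0)
Conditions: Bu4NF (6 equiv), THF, Ar, 0 °C to 40 °C; cold 0.5 M HCl to pH 4
Reagents that add atoms: none
Why: Fluoride-induced desilylation attacks silicon at all three sites, freeing both phenoxides directly and the carboxylate by β-elimination of ethene from the 2-(trimethylsilyl)ethyl ester, so the acyl carbon shielded by two ortho groups is never attacked and neither strong acid nor high heat reaches the prenyl groups or the decarboxylation-prone acid.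

Compound list
1 | dimethyl 3-oxopentanedioate | COC(=O)CC(=O)CC(=O)OC | starting material
2 | bis[2-(trimethylsilyl)ethyl] 3-oxopentanedioate | C[Si](C)(C)CCOC(=O)CC(=O)CC(=O)OCC[Si](C)(C)C | intermediate
3 | prenyl bromide (1-bromo-3-methylbut-2-ene) | CC(C)=CCBr | starting material
4 | bis[2-(trimethylsilyl)ethyl] 2-(3-methylbut-2-enyl)-3-oxopentanedioate (racemic, labile centre) | C[Si](C)(C)CCOC(=O)CC(=O)C(CC=C(C)C)C(=O)OCC[Si](C)(C)C | intermediate
5 | 3-(4-hydroxyphenyl)propanoic acid | OC(=O)CCc1ccc(O)cc1 | starting material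
6 | triisopropylsilyl 3-[4-(triisopropylsilyloxy)phenyl]propanoate | CC(C)[Si](OC(=O)CCc1ccc(O[Si](C(C)C)(C(C)C)C(C)C)cc1)(C(C)C)C(C)C | intermediate
7 | 3-[4-(triisopropylsilyloxy)phenyl]propanoic acid | OC(=O)CCc1ccc(O[Si](C(C)C)(C(C)C)C(C)C)cc1 | intermediate
8 | 3-[4-(triisopropylsilyloxy)phenyl]propanoyl chloride | ClC(=O)CCc1ccc(O[Si](C(C)C)(C(C)C)C(C)C)cc1 | intermediate
9 | bis[2-(trimethylsilyl)ethyl] 2-(3-methylbut-2-enyl)-3-oxo-4-{3-[4-(triisopropylsilyloxy)phenyl]propanoyl}pentanedioate (tautomer and epimer mixture, labile centres) | C[Si](C)(C)CCOC(=O)C(CC=C(C)C)C(=O)C(C(=O)OCC[Si](C)(C)C)C(=O)CCc1ccc(O[Si](C(C)C)(C(C)C)C(C)C)cc1 | intermediate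
10 | 2-(trimethylsilyl)ethyl 4-hydroxy-3-(3-methylbut-2-enyl)-2-oxo-6-{2-[4-(triisopropylsilyloxy)phenyl]ethyl}-2H-pyran-5-carboxylate | C[Si](C)(C)CCOC(=O)C1=C(CCc2ccc(O[Si](C(C)C)(C(C)C)C(C)C)cc2)OC(=O)C(CC=C(C)C)=C1O | intermediate
11 | 2-(trimethylsilyl)ethyl 4-methoxy-3-(3-methylbut-2-enyl)-2-oxo-6-{2-[4-(triisopropylsilyloxy)phenyl]ethyl}-2H-pyran-5-carboxylate | C[Si](C)(C)CCOC(=O)C1=C(CCc2ccc(O[Si](C(C)C)(C(C)C)C(C)C)cc2)OC(=O)C(CC=C(C)C)=C1OC | intermediate
12 | 4-methylpent-3-enoic acid | CC(C)=CCC(=O)O | starting material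
13 | methyl 4-methylpent-3-enoate | COC(=O)CC=C(C)C | intermediate
14 | lithium 1,1-dibromo-5-methylhexa-1,4-dien-2-olate | [Li]OC(CC=C(C)C)=C(Br)Br | intermediate
15 | lithium 5-methylhex-4-en-1-yn-1-olate | [Li]OC#CCC=C(C)C | intermediate
16 | triisopropyl(5-methylhex-4-en-1-ynyloxy)silane | CC(C)=CCC#CO[Si](C(C)C)(C(C)C)C(C)C | intermediate
17 | 2-(trimethylsilyl)ethyl 5-methoxy-4,7-bis(3-methylbut-2-enyl)-3-oxo-8-(triisopropylsilyloxy)-1-{2-[4-(triisopropylsilyloxy)phenyl]ethyl}-2-oxabicyclo[2.2.2]octa-5,7-diene-6-carboxylate (racemic, one enantiomer drawn) | O=C1O[C@]2(CCc3ccc(O[Si](C(C)C)(C(C)C)C(C)C)cc3)C(C(=O)OCC[Si](C)(C)C)=C(OC)[C@@]1(CC=C(C)C)C(O[Si](C(C)C)(C(C)C)C(C)C)=C2CC=C(C)C | intermediate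
18 | 2-(trimethylsilyl)ethyl 2-methoxy-3,5-bis(3-methylbut-2-enyl)-4-(triisopropylsilyloxy)-6-{2-[4-(triisopropylsilyloxy)phenyl]ethyl}benzoate | C[Si](C)(C)CCOC(=O)c1c(OC)c(CC=C(C)C)c(O[Si](C(C)C)(C(C)C)C(C)C)c(CC=C(C)C)c1CCc1ccc(O[Si](C(C)C)(C(C)C)C(C)C)cc1 | intermediate
19 | 4-hydroxy-6-[2-(4-hydroxyphenyl)ethyl]-2-methoxy-3,5-bis(3-methylbut-2-enyl)benzoic acid | COc1c(CC=C(C)C)c(O)c(CC=C(C)C)c(CCc2ccc(O)cc2)c1C(=O)O | target

Total step count: 10.
Longest linear sequence: 6 steps (1, 2, 5, 6, 9, 10). The branch 3, 4, 5, 6, 9, 10 is equally long.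

Steps most likely to fail

1. Step 9.
- **Risk:** The cycloaddition may be too slow, because the 4-methoxy donor and four substituents raise the diene LUMO and crowd both termini. Side processes could then take over: thermal oxygen-to-carbon silyl migration of the ynol ether to a silylketene, its oligomerisation, or four-membered closure of the zwitterion onto C5.
- **Fallback:** It sets out from 11 and keeps the same two ring bonds, but uses a more nucleophilic, less crowded sp2 dienophile, following the known cycloaddition of 2-pyrone carboxylates with ketene acetals. Purchased 5-methylhex-4-enoic acid is treated with LiN(i-Pr)2 (2.2 equiv) and Me3SiCl in THF to give 1,1-bis(trimethylsilyloxy)-5-methylhexa-1,4-diene F1.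
- Heating F1 with 11 in toluene should bond its CH terminus to C6 and its acetal carbon to C3. Loss of CO2 and then of trimethylsilanol from the cyclohexadiene should give 2-(trimethylsilyl)ethyl 2-methoxy-3,5-bis(3-methylbut-2-enyl)-4-(trimethylsilyloxy)-6-{2-[4-(triisopropylsilyloxy)phenyl]ethyl}benzoate F2.
- **Return:** Crude F2 is treated with Bu4NF as in step 10, and the route is rejoined at 19.

2. Step 8.
- **Risk:** The lithium bases may enolise the doubly activated α-methylene of 13 in competition with addition, with drift of the alkene into conjugation. The excess alkyllithium may also isomerise the skipped enyne.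
- **Fallback:** It sets out from 3 and makes the ynolate by oxidising an acetylide instead of homologating an ester. CuCl-catalysed coupling of 3 with HC≡CMgBr in THF should give 5-methylhex-4-en-1-yne F3 by attack at the primary allyl terminus.
- n-BuLi (1 equiv, −78 °C) converts F3 into (5-methylhex-4-en-1-ynyl)lithium F4. LiOOt-Bu, made from t-BuOOH and LiN(SiMe3)2, then transfers oxygen at −78 to 0 °C to give the same ynolate 15.
- **Return:** i-Pr3SiOTf at −78 °C traps 15, and the route is rejoined at 16.

3. Step 5.
- **Risk:** Acylation may drift to oxygen or to the prenyl-bearing carbon, or the new acyl group may be lost by retro-Claisen cleavage during work-up. Ring closure onto the ester next to a tertiary carbon may also be slow enough for DBU to begin removing the phenol silyl group.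
- **Fallback:** It sets out from 2 and 8 and installs the prenyl group after the ring is made. The same MgCl2/pyridine acylation on the symmetrical, unhindered diester should give bis[2-(trimethylsilyl)ethyl] 3-oxo-2-{3-[4-(triisopropylsilyloxy)phenyl]propanoyl}pentanedioate F5. DBU in toluene should close F5 to 2-(trimethylsilyl)ethyl 4-hydroxy-2-oxo-6-{2-[4-(triisopropylsilyloxy)phenyl]ethyl}-2H-pyran-5-carboxylate F6.
- A Tsuji–Trost allylation of F6 with methyl 3-methylbut-2-enyl carbonate and Pd(PPh3)4 (zerovalent palladium) in THF at 50 °C then introduces the prenyl group. O-allylated material re-ionises and funnels to the C3-alkylated pyrone, and the soft nucleophile attacks the unsubstituted allyl terminus.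
- **Return:** The route is rejoined at 10.

Further compounds
F1 | step 9 | 1,1-bis(trimethylsilyloxy)-5-methylhexa-1,4-diene | CC(C)=CCC=C(O[Si](C)(C)C)O[Si](C)(C)C
F2 | step 9 | 2-(trimethylsilyl)ethyl 2-methoxy-3,5-bis(3-methylbut-2-enyl)-4-(trimethylsilyloxy)-6-{2-[4-(triisopropylsilyloxy)phenyl]ethyl}benzoate | C[Si](C)(C)CCOC(=O)c1c(OC)c(CC=C(C)C)c(O[Si](C)(C)C)c(CC=C(C)C)c1CCc1ccc(O[Si](C(C)C)(C(C)C)C(C)C)cc1
F3 | step 8 | 5-methylhex-4-en-1-yne | C#CCC=C(C)C
F4 | step 8 | (5-methylhex-4-en-1-ynyl)lithium | [Li]C#CCC=C(C)C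
F5 | step 5 | bis[2-(trimethylsilyl)ethyl] 3-oxo-2-{3-[4-(triisopropylsilyloxy)phenyl]propanoyl}pentanedioate | C[Si](C)(C)CCOC(=O)CC(=O)C(C(=O)OCC[Si](C)(C)C)C(=O)CCc1ccc(O[Si](C(C)C)(C(C)C)C(C)C)cc1
F6 | step 5 | 2-(trimethylsilyl)ethyl 4-hydroxy-2-oxo-6-{2-[4-(triisopropylsilyloxy)phenyl]ethyl}-2H-pyran-5-carboxylate | C[Si](C)(C)CCOC(=O)C1=C(CCc2ccc(O[Si](C(C)C)(C(C)C)C(C)C)cc2)OC(=O)C=C1O
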